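**Retrosynthetic overview**
1. The δ-lactone (ring B) of the dihydroisocoumarin is opened at two bonds at once, C1–C8a and O2–C3. The C1(=O)–O2 unit is CO2, and what remains is the open-chain resorcinol 11 carrying a mesylate on the future C3.
2. Enabling feature: C8a is the carbon of a 5-alkylresorcinol ring (ring A) that lies ortho to the C8 hydroxyl and para to the C6 hydroxyl, the innate site of Kolbe–Schmitt carboxylation. C3 is a secondary sp3 carbon two atoms away (via C4a–C4), so the new carboxylate closes ring B 6-exo-tet with inversion.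
3. 11 comes from one hydrogenation of 10 (alkene saturation plus loss of both benzyl ethers); 10 comes from cross-metathesis of mesylate 5 with homoallylic alcohol 9.
4. 5: aryl Grignard 3 plus (S)-epoxide 2, then mesylation. 9: (S)-epichlorohydrin 6 to (S)-epoxide 8, then vinyl Grignard opening.
5. Ring order: ring A is bought; ring B is the only ring made, in the last step, which delivers the target with no protecting group left.

Key step: step 7

Remark: the cross-metathesis product 10 is expected as an E/Z mixture; the hydrogenation that follows erases the geometry, so the E isomer is drawn.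

**Step 1**
Reactants: 1 1,3-bis(benzyloxy)-5-bromobenzene; 2 (2S)-2-(but-3-en-1-yl)oxirane
Product: 4 (2S)-1-[3,5-bis(benzyloxy)phenyl]hex-5-en-2-ol, via arylmagnesium bromide 3 (not isolated)
Conditions: Mg, I2 (cat.), THF, reflux; then CuI (10 mol%), 2, −30 → 0 °C; aq. NH4Cl
Reagents that add atoms: magnesium, [Mg] (held in 3 only; no reagent atom remains in 4)
Why: Copper-catalysed SN2 ring opening of a terminal epoxide by an aryl Grignard reagent goes at the unsubstituted carbon, so the C–O bond at the stereocentre of 2 is untouched and its (S) configuration is carried into 4.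

**Step 2**
Reactants: 4 (2S)-1-[3,5-bis(benzyloxy)phenyl]hex-5-en-2-ol
Product: 5 (2S)-1-[3,5-bis(benzyloxy)phenyl]hex-5-en-2-yl methanesulfonate
Conditions: MsCl, Et3N, CH2Cl2, 0 °C
Reagents that add atoms: methanesulfonyl chloride, CS(=O)(=O)Cl
Why: Sulfonate ester formation takes place at oxygen with retention, which installs the (S)-configured leaving group that the later lactonization inverts, and it differentiates this carbinol from the one brought in by 9.

**Step 3**
Reactants: 6 (S)-epichlorohydrin [(2S)-2-(chloromethyl)oxirane]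
Product: 8 (2S)-2-pentyloxirane, via chlorohydrin alkoxide 7 (not isolated)
Conditions: n-BuMgCl, CuI (5 mol%), THF, −40 °C; then 5 M aq. NaOH, same flask, rt; distillation
Reagents that add atoms: n-butylmagnesium chloride, CCCC[Mg]Cl
Why: Copper-catalysed Grignard opening of epichlorohydrin at the epoxide CH2, followed by Williamson ring closure of the chlorohydrin, moves the oxirane to the other terminus without touching the stereocentre, so the chiral-pool (S) centre is retained.

**Step 4**
Reactants: 8 (2S)-2-pentyloxirane
Product: 9 (4S)-non-1-en-4-ol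
Conditions: vinylmagnesium bromide, CuI (10 mol%), THF, −30 → 0 °C; aq. NH4Cl
Reagents that add atoms: vinylmagnesium bromide, C=C[Mg]Br
Why: Copper-catalysed vinyl Grignard opening of the terminal epoxide at CH2 gives the homoallylic alcohol whose (S) carbinol is inherited unchanged from 8.

**Step 5**
Reactants: 5 (2S)-1-[3,5-bis(benzyloxy)phenyl]hex-5-en-2-yl methanesulfonate; 9 (4S)-non-1-en-4-ol
Product: 10 (2S,5E,8S)-1-[3,5-bis(benzyloxy)phenyl]-8-hydroxytridec-5-en-2-yl methanesulfonate (E/Z mixture expected)
Conditions: 9 (3 equiv), second-generation Grubbs catalyst RuCl2(=CHPh)(PCy3)(H2IMes) (5 mol%), 1,4-benzoquinone (10 mol%), CH2Cl2, 40 °C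
Reagents that add atoms: none
Why: Olefin cross-metathesis of two unhindered terminal alkenes releases ethene, the excess of the cheaper partner 9 should drive 5 into the cross product, and the mesylate, benzyl ethers and free alcohol are tolerated by the ruthenium carbene.

**Step 6**
Reactants: 10 (2S,5E,8S)-1-[3,5-bis(benzyloxy)phenyl]-8-hydroxytridec-5-en-2-yl methanesulfonate
Product: 11 (2S,8S)-1-(3,5-dihydroxyphenyl)-8-hydroxytridecan-2-yl methanesulfonate
Conditions: H2 (1 atm), 10% Pd/C, EtOAc, rt
Reagents that add atoms: none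
Why: Heterogeneous catalytic hydrogenation should saturate the disubstituted alkene and hydrogenolyse both aryl benzyl ethers in one operation, while the alkyl mesylate (not benzylic, not allylic) and both stereocentres are inert under neutral conditions.

**Step 7**
Reactants: 11 (2S,8S)-1-(3,5-dihydroxyphenyl)-8-hydroxytridecan-2-yl methanesulfonate
Product: 13 (3R)-6,8-dihydroxy-3-[(6S)-6-hydroxyundecyl]-3,4-dihydro-1H-isochromen-1-one, via amidinium salicylate 12 (not isolated)
Conditions: DBU (4 equiv), CO2 (1 atm), MeCN (0.03 M), 30 °C, then 50 °C; 1 M HCl work-up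
Reagents that add atoms: carbon dioxide, O=C=O
Why: Proposed new method: the amidinium resorcinolate of 11 should add through the ring carbon that is ortho to one oxygen, para to the other and next to the side chain to CO2, as in a Kolbe–Schmitt carboxylation, and the salicylate 12 so formed should displace the neighbouring secondary mesylate through its carboxylate oxygen, which closes ring B by a 6-exo-tet SN2 lactonization; the closest known reaction types are the amidine-base Kolbe–Schmitt carboxylation of resorcinols under one atmosphere of CO2 and the alkylation of amidinium carboxylates by alkyl sulfonates, here joined in one domino. The C3 stereocentre is set by the substrate alone, since backside attack inverts the (S)-mesylate carbon to (R) and the remote (S) carbinol is not touched. The step needs site selectivity between the two equivalent ring carbons flanking the chain and the carbon between the two hydroxyls: carboxylation at the latter is reversible and its carboxylate cannot reach the mesylate, so only the wanted regioisomer is drained irreversibly into the lactone, which also pulls the unfavourable carboxylation equilibrium forward. Phenoxide O-alkylation is impossible within the molecule because both oxygens are meta to the chain, and between molecules it is held back by dilution. Elimination to the styrene is the remaining competitor and should be kept down by the weak base pair (phenoxide and amidinium under CO2) and the low temperature; the side-chain alcohol may form an alkyl carbonate salt reversibly, which reverts on acidic work-up.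

**Compound list**
1 | 1,3-bis(benzyloxy)-5-bromobenzene | Brc1cc(OCc2ccccc2)cc(OCc2ccccc2)c1 | starting material
2 | (2S)-2-(but-3-en-1-yl)oxirane [(S)-1,2-epoxyhex-5-ene] | C=CCC[C@H]1CO1 | starting material
3 | [3,5-bis(benzyloxy)phenyl]magnesium bromide | Br[Mg]c1cc(OCc2ccccc2)cc(OCc2ccccc2)c1 | intermediate
4 | (2S)-1-[3,5-bis(benzyloxy)phenyl]hex-5-en-2-ol | C=CCC[C@H](O)Cc1cc(OCc2ccccc2)cc(OCc2ccccc2)c1 | intermediate
5 | (2S)-1-[3,5-bis(benzyloxy)phenyl]hex-5-en-2-yl methanesulfonate | C=CCC[C@H](OS(C)(=O)=O)Cc1cc(OCc2ccccc2)cc(OCc2ccccc2)c1 | intermediate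
6 | (S)-epichlorohydrin, (2S)-2-(chloromethyl)oxirane | ClC[C@@H]1CO1 | starting material
7 | (2S)-1-chloroheptan-2-ol (present as its magnesium alkoxide; drawn as the alcohol) | CCCCC[C@H](O)CCl | intermediate
8 | (2S)-2-pentyloxirane [(S)-1,2-epoxyheptane] | CCCCC[C@H]1CO1 | intermediate
9 | (4S)-non-1-en-4-ol | CCCCC[C@H](O)CC=C | intermediate
10 | (2S,5E,8S)-1-[3,5-bis(benzyloxy)phenyl]-8-hydroxytridec-5-en-2-yl methanesulfonate | CCCCC[C@H](O)C/C=C/CC[C@H](OS(C)(=O)=O)Cc1cc(OCc2ccccc2)cc(OCc2ccccc2)c1 | intermediate
11 | (2S,8S)-1-(3,5-dihydroxyphenyl)-8-hydroxytridecan-2-yl methanesulfonate | CCCCC[C@H](O)CCCCC[C@H](OS(C)(=O)=O)Cc1cc(O)cc(O)c1 | intermediate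
12 | 2,4-dihydroxy-6-[(2S,8S)-8-hydroxy-2-(methanesulfonyloxy)tridecyl]benzoate, amidinium salt (drawn as the free acid) | CCCCC[C@H](O)CCCCC[C@H](OS(C)(=O)=O)Cc1cc(O)cc(O)c1C(=O)O | intermediate
13 | (3R)-6,8-dihydroxy-3-[(6S)-6-hydroxyundecyl]-3,4-dihydro-1H-isochromen-1-one | CCCCC[C@H](O)CCCCC[C@@H]1Cc2cc(O)cc(O)c2C(=O)O1 | target

**Step count**
Total: 7 steps. Longest linear sequence: 5 steps (steps 1, 2, 5, 6, 7; the branch through steps 3 and 4 is equally long).

**Steps most likely to fail**

1. Step 7 (proposed new method). Two processes could defeat it: base-induced E2 loss of methanesulfonate toward the conjugated styrene before the ring carbon is carboxylated, or a carboxylation that stalls on the wrong side of its equilibrium. The fallback uses only known reactions and sets out from 5. Vilsmeier–Haack formylation (POCl3, DMF, 0 °C → rt), which on 1-alkyl-3,5-dialkoxybenzenes goes ortho to the alkyl group and para to an ether, should give (2S)-1-[3,5-bis(benzyloxy)-2-formylphenyl]hex-5-en-2-yl methanesulfonate F1. Pinnick oxidation (NaClO2, NaH2PO4, 2-methylbut-2-ene, t-BuOH/H2O) should give 2,4-bis(benzyloxy)-6-[(2S)-2-(methanesulfonyloxy)hex-5-en-1-yl]benzoic acid F2. K2CO3 in DMF should close the lactone by carboxylate SN2 with inversion to (3R)-6,8-bis(benzyloxy)-3-(but-3-en-1-yl)-3,4-dihydro-1H-isochromen-1-one F3. Cross-metathesis of F3 with 9 under the conditions of step 5 should give (3R)-6,8-bis(benzyloxy)-3-[(3E,6S)-6-hydroxyundec-3-en-1-yl]-3,4-dihydro-1H-isochromen-1-one F4. Hydrogenation (H2, 10% Pd/C, EtOAc) then saturates the alkene and removes both benzyl groups, and the fallback comes back to the route at 13.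

2. Step 5. Both partners are unhindered terminal alkenes of the same reactivity class, so statistical homodimerization and ruthenium hydride-induced double-bond migration could erode the cross product. The fallback replaces metathesis by epoxide openings; it sets out from 8 and from the Grignard reagent 3 (made from 1). Hex-5-en-1-ylmagnesium bromide F5 (from 6-bromohex-1-ene and Mg) opens 8 under CuI catalysis to (6S)-tridec-12-en-6-ol F6. NaH and benzyl bromide give ({[(6S)-tridec-12-en-6-yl]oxy}methyl)benzene F7. mCPBA gives 2-[(6S)-6-(benzyloxy)undecyl]oxirane F8 as a mixture at the oxirane carbon. Hydrolytic kinetic resolution with (S,S)-(salen)Co(OAc) (trivalent cobalt; salen = N,N'-bis(3,5-di-tert-butylsalicylidene)cyclohexane-1,2-diamine dianion; the catalyst enantiomer expected to hydrolyse the (2R)-epoxide) and 0.55 equiv H2O should leave (2S)-2-[(6S)-6-(benzyloxy)undecyl]oxirane F9. Opening of F9 with 3 and CuI gives (2S,8S)-1-[3,5-bis(benzyloxy)phenyl]-8-(benzyloxy)tridecan-2-ol F10. MsCl and Et3N give (2S,8S)-1-[3,5-bis(benzyloxy)phenyl]-8-(benzyloxy)tridecan-2-yl methanesulfonate F11. Hydrogenolysis of all three benzyl ethers (H2, 10% Pd/C, EtOAc) brings the fallback back to the route at 11.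

3. Step 6. Prolonged hydrogenolysis could cost the mesylate by solvolysis or elimination, and ruthenium residues from step 5 could poison the palladium and leave the alkene or a benzyl ether in place. The fallback avoids hydrogen and palladium; it sets out from 10. Diimide reduction (2-nitrobenzenesulfonohydrazide, Et3N, CH2Cl2, rt) should give (2S,8S)-1-[3,5-bis(benzyloxy)phenyl]-8-hydroxytridecan-2-yl methanesulfonate F12. Lewis-acid debenzylation with BCl3 and pentamethylbenzene (CH2Cl2, −78 °C) should then free both phenols, and the fallback comes back to the route at 11.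

**Further compounds**
F1 | step 7 | (2S)-1-[3,5-bis(benzyloxy)-2-formylphenyl]hex-5-en-2-yl methanesulfonate | C=CCC[C@H](OS(C)(=O)=O)Cc1cc(OCc2ccccc2)cc(OCc2ccccc2)c1C=O
F2 | step 7 | 2,4-bis(benzyloxy)-6-[(2S)-2-(methanesulfonyloxy)hex-5-en-1-yl]benzoic acid | C=CCC[C@H](OS(C)(=O)=O)Cc1cc(OCc2ccccc2)cc(OCc2ccccc2)c1C(=O)O
F3 | step 7 | (3R)-6,8-bis(benzyloxy)-3-(but-3-en-1-yl)-3,4-dihydro-1H-isochromen-1-one | C=CCC[C@@H]1Cc2cc(OCc3ccccc3)cc(OCc3ccccc3)c2C(=O)O1
F4 | step 7 | (3R)-6,8-bis(benzyloxy)-3-[(3E,6S)-6-hydroxyundec-3-en-1-yl]-3,4-dihydro-1H-isochromen-1-one | CCCCC[C@H](O)C/C=C/CC[C@@H]1Cc2cc(OCc3ccccc3)cc(OCc3ccccc3)c2C(=O)O1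
F5 | step 5 | hex-5-en-1-ylmagnesium bromide | C=CCCCC[Mg]Br
F6 | step 5 | (6S)-tridec-12-en-6-ol | CCCCC[C@H](O)CCCCCC=C
F7 | step 5 | ({[(6S)-tridec-12-en-6-yl]oxy}methyl)benzene | CCCCC[C@H](OCc1ccccc1)CCCCCC=C
F8 | step 5 | 2-[(6S)-6-(benzyloxy)undecyl]oxirane, mixture at the oxirane carbon | CCCCC[C@H](OCc1ccccc1)CCCCCC1CO1
F9 | step 5 | (2S)-2-[(6S)-6-(benzyloxy)undecyl]oxirane | CCCCC[C@H](OCc1ccccc1)CCCCC[C@H]1CO1
F10 | step 5 | (2S,8S)-1-[3,5-bis(benzyloxy)phenyl]-8-(benzyloxy)tridecan-2-ol | CCCCC[C@H](OCc1ccccc1)CCCCC[C@H](O)Cc1cc(OCc2ccccc2)cc(OCc2ccccc2)c1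
F11 | step 5 | (2S,8S)-1-[3,5-bis(benzyloxy)phenyl]-8-(benzyloxy)tridecan-2-yl methanesulfonate | CCCCC[C@H](OCc1ccccc1)CCCCC[C@H](OS(C)(=O)=O)Cc1cc(OCc2ccccc2)cc(OCc2ccccc2)c1
F12 | step 6 | (2S,8S)-1-[3,5-bis(benzyloxy)phenyl]-8-hydroxytridecan-2-yl methanesulfonate | CCCCC[C@H](O)CCCCC[C@H](OS(C)(=O)=O)Cc1cc(OCc2ccccc2)cc(OCc2ccccc2)c1
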